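**Retrosynthetic overview**
- The target is reached by one hydrogenation from a macrocyclic stilbene bis(benzyl ether); the 18-membered ring is closed by an intramolecular Wittig reaction between a ring A aldehyde and a ring D benzylic phosphonium salt.
- The open-chain precursor comes from SNAr of a ring B phenol onto a ring A 2-fluorobenzaldehyde (ring A–O–ring B ether).
- The ring B–CH2CH2–ring C bridge is the key C–C bond: Perkin (aldol-type) condensation of a ring C/ring D diaryl ether aldehyde with a ring B arylacetic acid, then decarboxylation and alkene saturation.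
- The ring C–O–ring D ether is made first by SNAr; the ring A piece comes from directed ortho-metalation/formylation of a fluoroanisole.
- All four benzene rings are purchased; the only ring formed is the macrocycle, in the penultimate step.

Assumption: the target has no stereocentre and no axial or planar descriptor, so it is made as the single achiral compound and no enantiocontrol is needed.

**Route**

Step 1
Reactants: 1 4-(benzyloxy)-3-hydroxybenzaldehyde + 2 methyl 4-fluorobenzoate
Product: 3 methyl 4-[2-(benzyloxy)-5-formylphenoxy]benzoate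
Conditions: Cs2CO3, DMSO, 110 °C
Reagents that add atoms: none
Why: SNAr (addition–elimination) in which the caesium phenoxide of 1 displaces the fluoride para to the ester, which stabilises the Meisenheimer adduct; no stereocentre is formed.

Step 2
Reactants: 3 methyl 4-[2-(benzyloxy)-5-formylphenoxy]benzoate + 4 2-(3-hydroxyphenyl)acetic acid
Product: 7 (E)-2-(3-acetoxyphenyl)-3-{4-(benzyloxy)-3-[4-(methoxycarbonyl)phenoxy]phenyl}prop-2-enoic acid, via acetic arylacetic mixed anhydride 5 (not isolated), via acetic diarylacrylic mixed anhydride 6 (not isolated)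
Conditions: Ac2O, Et3N, 120 °C; then H2O, 90 °C
Reagents that add atoms: acetic anhydride CC(=O)OC(C)=O
Why: Perkin (Oglialoro) condensation, an intermolecular aldol-type condensation in which Et3N enolises mixed anhydride 5 at its benzylic CH2, the enolate adds to aldehyde 3 and elimination gives under thermodynamic control the (E)-acid with the two aryl groups cis, while the phenol is acetylated in passing and water cleaves the anhydride 6.

Step 3
Reactants: 7 (E)-2-(3-acetoxyphenyl)-3-{4-(benzyloxy)-3-[4-(methoxycarbonyl)phenoxy]phenyl}prop-2-enoic acid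
Product: 8 methyl 4-{5-[(Z)-2-(3-acetoxyphenyl)ethenyl]-2-(benzyloxy)phenoxy}benzoate
Conditions: Cu powder (cat.), quinoline, 210 °C, N2
Reagents that add atoms: none
Why: Copper-mediated thermal protodecarboxylation of an α-arylcinnamic acid proceeds with retention of alkene geometry to the (Z)-stilbene, and the geometry is of no consequence because step 5 saturates the alkene.

Step 4
Reactants: 8 methyl 4-{5-[(Z)-2-(3-acetoxyphenyl)ethenyl]-2-(benzyloxy)phenoxy}benzoate
Product: 9 3-[(Z)-2-{4-(benzyloxy)-3-[4-(hydroxymethyl)phenoxy]phenyl}ethenyl]phenol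
Conditions: LiAlH4, THF, 0 °C to rt; aqueous work-up
Reagents that add atoms: none
Why: Hydride reduction converts the methyl benzoate into the benzylic alcohol and cleaves the aryl acetate in the same operation, while the stilbene, benzyl ether and diaryl ether are inert to LiAlH4.

Step 5
Reactants: 9 3-[(Z)-2-{4-(benzyloxy)-3-[4-(hydroxymethyl)phenoxy]phenyl}ethenyl]phenol
Product: 10 3-(2-{4-(benzyloxy)-3-[4-(hydroxymethyl)phenoxy]phenyl}ethyl)phenol
Conditions: TsNHNH2 (excess), NaOAc, DME/H2O, reflux
Reagents that add atoms: none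
Why: Diimide reduction (concerted syn transfer of two hydrogens from HN=NH) saturates the stilbene without hydrogenolysis of the benzyl ether, which must stay in place to keep the ring C oxygen distinct from the free ring B phenol.

Step 6
Reactants: 11 3-fluoro-4-methoxyphenol
Product: 12 2-fluoro-1-methoxy-4-(methoxymethoxy)benzene
Conditions: NaH, THF, 0 °C; MOMCl, 0 °C to rt
Reagents that add atoms: chloromethyl methyl ether COCCl
Why: Williamson-type O-alkylation of the sodium phenoxide installs the MOM ether, a strong directing group for the metalation in step 7.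

Step 7
Reactants: 12 2-fluoro-1-methoxy-4-(methoxymethoxy)benzene
Product: 14 2-fluoro-3-methoxy-6-(methoxymethoxy)benzaldehyde, via aryllithium 13 (not isolated)
Conditions: n-BuLi, THF, −78 °C; DMF, −78 °C to rt; H2O
Reagents that add atoms: N,N-dimethylformamide CN(C)C=O
Why: Directed ortho-metalation occurs at the most acidic position, flanked by F and OMOM, at a temperature below that of LiF loss, and DMF formylates the aryllithium.

Step 8
Reactants: 14 2-fluoro-3-methoxy-6-(methoxymethoxy)benzaldehyde
Product: 15 2-fluoro-6-hydroxy-3-methoxybenzaldehyde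
Conditions: 3 M aq. HCl, THF, 50 °C
Reagents that add atoms: none
Why: Acid-catalysed hydrolysis of the MOM acetal frees the phenol while the aryl fluoride, methyl ether and aldehyde are untouched.

Step 9
Reactants: 15 2-fluoro-6-hydroxy-3-methoxybenzaldehyde
Product: 16 6-(benzyloxy)-2-fluoro-3-methoxybenzaldehyde
Conditions: BnBr, K2CO3, DMF, 50 °C
Reagents that add atoms: benzyl bromide BrCc1ccccc1
Why: Williamson ether synthesis puts on a benzyl group that survives steps 10 to 13 and is removed together with the ring C benzyl ether in step 14.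

Step 10
Reactants: 10 3-(2-{4-(benzyloxy)-3-[4-(hydroxymethyl)phenoxy]phenyl}ethyl)phenol + 16 6-(benzyloxy)-2-fluoro-3-methoxybenzaldehyde
Product: 17 6-(benzyloxy)-2-[3-(2-{4-(benzyloxy)-3-[4-(hydroxymethyl)phenoxy]phenyl}ethyl)phenoxy]-3-methoxybenzaldehyde
Conditions: Cs2CO3, DMSO, 100 °C
Reagents that add atoms: none
Why: SNAr at the fluoride ortho to the formyl group, which stabilises the Meisenheimer adduct; the carbonate ionises only the phenol of 10, so the benzylic alcohol does not compete.

Step 11
Reactants: 17 6-(benzyloxy)-2-[3-(2-{4-(benzyloxy)-3-[4-(hydroxymethyl)phenoxy]phenyl}ethyl)phenoxy]-3-methoxybenzaldehyde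
Product: 18 6-(benzyloxy)-2-[3-(2-{4-(benzyloxy)-3-[4-(bromomethyl)phenoxy]phenyl}ethyl)phenoxy]-3-methoxybenzaldehyde
Conditions: PBr3, CH2Cl2, 0 °C
Reagents that add atoms: phosphorus tribromide BrP(Br)Br
Why: Bromination of the electron-rich benzylic alcohol via its phosphite ester and bromide displacement is fast at 0 °C and leaves the hindered aryl aldehyde alone.

Step 12
Reactants: 18 6-(benzyloxy)-2-[3-(2-{4-(benzyloxy)-3-[4-(bromomethyl)phenoxy]phenyl}ethyl)phenoxy]-3-methoxybenzaldehyde
Product: 19 {4-[2-(benzyloxy)-5-(2-{3-[3-(benzyloxy)-2-formyl-6-methoxyphenoxy]phenyl}ethyl)phenoxy]benzyl}triphenylphosphonium bromide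
Conditions: PPh3, toluene, 90 °C
Reagents that add atoms: triphenylphosphine c1ccc(cc1)P(c1ccccc1)c1ccccc1
Why: SN2 quaternisation of PPh3 by the benzylic bromide gives the phosphonium salt, which precipitates from toluene and is stable next to the aldehyde until base is added.

Step 13
Reactants: 19 {4-[2-(benzyloxy)-5-(2-{3-[3-(benzyloxy)-2-formyl-6-methoxyphenoxy]phenyl}ethyl)phenoxy]benzyl}triphenylphosphonium bromide
Product: 21 (Z)-macrocyclic stilbene bis(benzyl ether) [target skeleton; cis CH=CH between ring A/ring D; OBn on ring A/ring C], via phosphonium ylide 20 (not isolated)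
Conditions: NaOMe, CH2Cl2, rt, syringe-pump addition of 19 over 12 h, final conc. ca. 1 mM
Reagents that add atoms: none
Why: Intramolecular Wittig olefination under high dilution, where slow addition keeps the ylide concentration minimal so that ring closure outruns oligomerisation; the Z-alkene is expected as main isomer and its geometry is erased in step 14.

Step 14
Reactants: 21 (Z)-macrocyclic stilbene bis(benzyl ether)
Product: 22 CNP0179896.0 (target)
Conditions: H2 (1 atm), Pd/C, EtOAc/MeOH, rt
Reagents that add atoms: none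
Why: Heterogeneous catalytic hydrogenation saturates the stilbene and hydrogenolyses both benzyl ethers in one operation to give the achiral target, in which no stereocentre is present.

**Compound list**
1 | 4-(benzyloxy)-3-hydroxybenzaldehyde | O=Cc1ccc(OCc2ccccc2)c(O)c1 | starting material
2 | methyl 4-fluorobenzoate | COC(=O)c1ccc(F)cc1 | starting material
3 | methyl 4-[2-(benzyloxy)-5-formylphenoxy]benzoate | COC(=O)c1ccc(Oc2cc(C=O)ccc2OCc2ccccc2)cc1 | intermediate
4 | 2-(3-hydroxyphenyl)acetic acid | OC(=O)Cc1cccc(O)c1 | starting material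
5 | acetic 2-(3-acetoxyphenyl)acetic anhydride (acetic arylacetic mixed anhydride) | CC(=O)OC(=O)Cc1cccc(OC(C)=O)c1 | intermediate
6 | acetic (E)-2-(3-acetoxyphenyl)-3-{4-(benzyloxy)-3-[4-(methoxycarbonyl)phenoxy]phenyl}prop-2-enoic anhydride (acetic diarylacrylic mixed anhydride) | CC(=O)OC(=O)/C(c1cccc(OC(C)=O)c1)=C/c1ccc(OCc2ccccc2)c(Oc2ccc(C(=O)OC)cc2)c1 | intermediate
7 | (E)-2-(3-acetoxyphenyl)-3-{4-(benzyloxy)-3-[4-(methoxycarbonyl)phenoxy]phenyl}prop-2-enoic acid (aryl groups cis) | OC(=O)/C(c1cccc(OC(C)=O)c1)=C/c1ccc(OCc2ccccc2)c(Oc2ccc(C(=O)OC)cc2)c1 | intermediate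
8 | methyl 4-{5-[(Z)-2-(3-acetoxyphenyl)ethenyl]-2-(benzyloxy)phenoxy}benzoate | CC(=O)Oc1cccc(/C=C\c2ccc(OCc3ccccc3)c(Oc3ccc(C(=O)OC)cc3)c2)c1 | intermediate
9 | 3-[(Z)-2-{4-(benzyloxy)-3-[4-(hydroxymethyl)phenoxy]phenyl}ethenyl]phenol | Oc1cccc(/C=C\c2ccc(OCc3ccccc3)c(Oc3ccc(CO)cc3)c2)c1 | intermediate
10 | 3-(2-{4-(benzyloxy)-3-[4-(hydroxymethyl)phenoxy]phenyl}ethyl)phenol | Oc1cccc(CCc2ccc(OCc3ccccc3)c(Oc3ccc(CO)cc3)c2)c1 | intermediate
11 | 3-fluoro-4-methoxyphenol | COc1ccc(O)cc1F | starting material
12 | 2-fluoro-1-methoxy-4-(methoxymethoxy)benzene | COCOc1ccc(OC)c(F)c1 | intermediate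
13 | [2-fluoro-3-methoxy-6-(methoxymethoxy)phenyl]lithium (aryllithium) | [Li]c1c(F)c(OC)ccc1OCOC | intermediate
14 | 2-fluoro-3-methoxy-6-(methoxymethoxy)benzaldehyde | COCOc1ccc(OC)c(F)c1C=O | intermediate
15 | 2-fluoro-6-hydroxy-3-methoxybenzaldehyde | COc1ccc(O)c(C=O)c1F | intermediate
16 | 6-(benzyloxy)-2-fluoro-3-methoxybenzaldehyde | COc1ccc(OCc2ccccc2)c(C=O)c1F | intermediate
17 | 6-(benzyloxy)-2-[3-(2-{4-(benzyloxy)-3-[4-(hydroxymethyl)phenoxy]phenyl}ethyl)phenoxy]-3-methoxybenzaldehyde | COc1ccc(OCc2ccccc2)c(C=O)c1Oc1cccc(CCc2ccc(OCc3ccccc3)c(Oc3ccc(CO)cc3)c2)c1 | intermediate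
18 | 6-(benzyloxy)-2-[3-(2-{4-(benzyloxy)-3-[4-(bromomethyl)phenoxy]phenyl}ethyl)phenoxy]-3-methoxybenzaldehyde | COc1ccc(OCc2ccccc2)c(C=O)c1Oc1cccc(CCc2ccc(OCc3ccccc3)c(Oc3ccc(CBr)cc3)c2)c1 | intermediate
19 | {4-[2-(benzyloxy)-5-(2-{3-[3-(benzyloxy)-2-formyl-6-methoxyphenoxy]phenyl}ethyl)phenoxy]benzyl}triphenylphosphonium bromide | COc1ccc(OCc2ccccc2)c(C=O)c1Oc1cccc(CCc2ccc(OCc3ccccc3)c(Oc3ccc(C[P+](c4ccccc4)(c4ccccc4)c4ccccc4)cc3)c2)c1.[Br-] | intermediate
20 | {4-[2-(benzyloxy)-5-(2-{3-[3-(benzyloxy)-2-formyl-6-methoxyphenoxy]phenyl}ethyl)phenoxy]benzylidene}triphenylphosphorane (phosphonium ylide) | COc1ccc(OCc2ccccc2)c(C=O)c1Oc1cccc(CCc2ccc(OCc3ccccc3)c(Oc3ccc(C=P(c4ccccc4)(c4ccccc4)c4ccccc4)cc3)c2)c1 | intermediate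
21 | (Z)-macrocyclic stilbene bis(benzyl ether): the target skeleton with a cis CH=CH bridge between ring A and ring D in place of CH2CH2 and benzyl ethers on the ring A and ring C hydroxyls | c1(/C=C\c2ccc(cc2)Oc2cc(ccc2OCc2ccccc2)CCc2cccc(c2)O3)c3c(OC)ccc1OCc1ccccc1 | intermediate
22 | CNP0179896.0: 18-membered bis(bibenzyl) macrocycle; ring A carries OMe, O–ring B, CH2CH2–ring D and OH on four adjacent carbons in that order; ring B is meta-linked; ring C carries OH ortho to O–ring D and para to the CH2CH2 bridge; ring D is para-linked; achiral | COc1ccc(O)c2c1Oc1cccc(c1)CCc1ccc(O)c(c1)Oc1ccc(cc1)CC2 | target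

**Step count and risks**
Total step count: 14. Longest linear sequence: 10 steps (1 → 3 → 7 → 8 → 9 → 10 → 17 → 18 → 19 → 21 → 22); the ring A branch (11 → 16) is 4 steps and joins at step 10.

The three steps most likely to fail are steps 3, 10 and 13.

Step 3: the 210 °C decarboxylation may erode the acetate, ester or benzyl ether or give poor mass balance. The fallback sets out from 7 and comes back at 10, removing the carboxyl group by a radical route instead of a thermal one. The acrylic C=C of 7 alone is hydrogenated (H2, Pd/C poisoned with Ph2S so that the benzyl ether is kept, EtOAc, rt) to racemic 2-(3-acetoxyphenyl)-3-{4-(benzyloxy)-3-[4-(methoxycarbonyl)phenoxy]phenyl}propanoic acid F1. This is converted (N-hydroxypyridine-2-thione, DCC, CH2Cl2, dark) into the Barton ester 2-thioxopyridin-1(2H)-yl 2-(3-acetoxyphenyl)-3-{4-(benzyloxy)-3-[4-(methoxycarbonyl)phenoxy]phenyl}propanoate F2. Reductive radical decarboxylation (t-BuSH, visible light, THF, rt) gives methyl 4-{5-[2-(3-acetoxyphenyl)ethyl]-2-(benzyloxy)phenoxy}benzoate F3 with the bridge already saturated. LiAlH4 (THF, 0 °C) then reduces the ester and cleaves the acetate to give 10, so steps 4 and 5 are not needed. The stereocentre of F1 and F2 is racemic and disappears in F3.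

Step 10: the fluoride is flanked by OMe and CHO on an electron-rich ring, and the phenol partner is an advanced intermediate. The fallback sets out from 10 and comes back at 17, replacing SNAr by a copper-catalysed Ullmann coupling with the iodo analogue of 16, built from purchased 2-hydroxy-5-methoxybenzaldehyde. MOM protection (NaH, MOMCl, THF) gives 5-methoxy-2-(methoxymethoxy)benzaldehyde F4. Directed ortho-lithiation between the formyl and methoxy groups, with the aldehyde masked in the flask by lithium N,N,N′-trimethylethylenediamide (then n-BuLi, THF, −20 °C), and quench with iodine gives 2-iodo-3-methoxy-6-(methoxymethoxy)benzaldehyde F5. MOM removal (aq. HCl, THF) gives 6-hydroxy-2-iodo-3-methoxybenzaldehyde F6, and benzylation (BnBr, K2CO3, DMF) gives 6-(benzyloxy)-2-iodo-3-methoxybenzaldehyde F7. Coupling of 10 with F7 (CuI, N,N-dimethylglycine, Cs2CO3, dioxane, 90 °C) gives 17; the phenol is arylated in preference to the benzylic alcohol and the ortho-formyl group assists the copper insertion.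

Step 13: macrocyclisation competes with oligomerisation and the aldehyde is di-ortho-substituted. The fallback sets out from 17 and comes back at 21, changing from ylide olefination to reductive carbonyl coupling. The benzylic alcohol of 17 is oxidised (MnO2, CH2Cl2, rt) to the dialdehyde 6-(benzyloxy)-2-[3-(2-{4-(benzyloxy)-3-(4-formylphenoxy)phenyl}ethyl)phenoxy]-3-methoxybenzaldehyde F8. Intramolecular McMurry coupling (TiCl4, Zn, pyridine, THF, reflux, syringe-pump addition at high dilution) closes the ring to the macrocyclic stilbene 21, which goes on to step 14; steps 11 and 12 are then not needed.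

**Further compounds**
F1 | step 3 | racemic 2-(3-acetoxyphenyl)-3-{4-(benzyloxy)-3-[4-(methoxycarbonyl)phenoxy]phenyl}propanoic acid | CC(=O)Oc1cccc(c1)C(Cc1ccc(OCc2ccccc2)c(Oc2ccc(C(=O)OC)cc2)c1)C(O)=O
F2 | step 3 | racemic 2-thioxopyridin-1(2H)-yl 2-(3-acetoxyphenyl)-3-{4-(benzyloxy)-3-[4-(methoxycarbonyl)phenoxy]phenyl}propanoate | CC(=O)Oc1cccc(c1)C(Cc1ccc(OCc2ccccc2)c(Oc2ccc(C(=O)OC)cc2)c1)C(=O)On1ccccc1=S
F3 | step 3 | methyl 4-{5-[2-(3-acetoxyphenyl)ethyl]-2-(benzyloxy)phenoxy}benzoate | CC(=O)Oc1cccc(CCc2ccc(OCc3ccccc3)c(Oc3ccc(C(=O)OC)cc3)c2)c1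
F4 | step 10 | 5-methoxy-2-(methoxymethoxy)benzaldehyde | COCOc1ccc(OC)cc1C=O
F5 | step 10 | 2-iodo-3-methoxy-6-(methoxymethoxy)benzaldehyde | COCOc1ccc(OC)c(I)c1C=O
F6 | step 10 | 6-hydroxy-2-iodo-3-methoxybenzaldehyde | COc1ccc(O)c(C=O)c1I
F7 | step 10 | 6-(benzyloxy)-2-iodo-3-methoxybenzaldehyde | COc1ccc(OCc2ccccc2)c(C=O)c1I
F8 | step 13 | 6-(benzyloxy)-2-[3-(2-{4-(benzyloxy)-3-(4-formylphenoxy)phenyl}ethyl)phenoxy]-3-methoxybenzaldehyde | COc1ccc(OCc2ccccc2)c(C=O)c1Oc1cccc(CCc2ccc(OCc3ccccc3)c(Oc3ccc(C=O)cc3)c2)c1
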